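**Remark on the chemistry:** water opens an α‑nitro epoxide at the carbon that does not carry the nitro group, so the hydrolysis product is written as the 4‑hydroxychroman‑3‑one 17; it and its 3‑hydroxy‑4‑keto isomer give the same 3,4‑dione on oxidation. The structures of the key‑step partners and product were rechecked atom by atom and need no correction. "Prenyl" means 3‑methylbut‑2‑en‑1‑yl and "MOM" means methoxymethyl. All stereocentres of intermediates are racemic and are erased before the target.

## Structural features

8‑Prenylkaempferol is a flavonol: benzene ring A is fused through C4a and C8a to the 4‑pyranone ring C, and the 4‑hydroxyphenyl ring B is joined to C2 by a single C–C bond. Ring A is substituted everywhere except C6: O1 on C8a, the prenyl chain on C8, hydroxyls on C7 and C5, and the C4 carbonyl on C4a; ring C carries an enolic hydroxyl at C3 beside that carbonyl. The target has no stereocentre. The stereocentres that appear on the way (C2 alone in 15, the contiguous C2–C3–C4 in 16, C2 and C4 in 17) are all destroyed, so none needs control. The fragile groups are the trisubstituted prenyl alkene (acid‑induced cyclisation onto the 7‑hydroxyl, electrophilic oxidants, halogens, hydrogenation) and the electron‑rich free polyphenol, so the phenols travel as acetals and every oxidant must be nucleophilic or alcohol‑selective. The real difficulty is twofold: placing the prenyl group on C8 and not on C6, and writing the C3 hydroxyl and C4 carbonyl into ring C without an electrophilic oxidant. The key step exploits C3, which lies between C4 (bonded to C4a of ring A) and C2 (bonded to O1 and ring B). A nitronate carbon serves as C3: it is generated when the ring A phenol oxygen adds to the nitroalkene carbon that becomes C2, and it then bonds to the formyl carbon that becomes C4, closing ring C. The nitro group later leaves and is replaced by oxygen.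

## Logic of the disconnections

**20 to 19.** The three aryl O–CH2OCH3 bonds are restored. The phenols must be masked during the base‑mediated annulation, the peroxide epoxidation and the oxidation, and one kind of acetal allows a single final unmasking. Nothing is gained in skeleton, but every earlier step runs on a non‑acidic substrate. The forward step needs acid mild enough not to cyclise the prenyl group onto the neighbouring hydroxyl.

**19 to 17 (through 18).** No skeletal bond is cut; the C4 carbonyl is taken back to a carbinol and the C2=C3 enol to its keto tautomer. This is done because an α‑ketol is what hydrolytic opening of a nitro epoxide delivers. The forward step needs an alcohol‑selective oxidant that ignores the trisubstituted alkene, after which aromatisation of the pyranone makes the tautomerisation irreversible.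

**17 to 16.** The C4–OH bond is cut and the C3 carbonyl is returned to a carbon bearing both the nitro group and the oxirane oxygen. The nitro epoxide is a latent α‑hydroxy ketone in which nitrite is the leaving group, so both ring C oxygens come from one functional group. The forward step must open the oxirane only at C4, which the fully substituted, nitro‑bearing C3 and the strongly donor‑stabilised benzylic C4 ensure, and it must stay non‑acidic.

**16 to 15.** The two oxirane C–O bonds are cut, returning to the nitroalkene. The cut is placed here because the nitroalkene is the only electron‑poor alkene in the molecule, so a nucleophilic peroxide distinguishes it from the prenyl alkene by polarity alone. The forward step needs a peroxide anion, not a peracid.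

**15 to 7 and 12.** O1–C2 and C3–C4 are cut, which splits the molecule into two pieces of similar size: ring A with C4 as a formyl group, and ring B with C2 and C3 as a nitrovinyl group. Both bonds form with natural polarity, and the nitrogen on C3 serves first as activating group and later as leaving group. The forward step requires that 7 has exactly one free hydroxyl, placed between the prenyl‑bearing carbon and the formyl‑bearing carbon, and that water is lost to make the sequence irreversible.

**7 to 5 (through 6).** The bond between the ring carbon (future C8) and the prenyl CH2 is cut and reconnected as an O–C(CH3)2 ether bond across a [3,3] shift. Direct C‑prenylation of such rings gives O/C and positional mixtures, whereas the sigmatropic shift delivers the chain only to the carbon next to the ether oxygen and turns the 1,1‑dimethylallyl group into a prenyl group by allyl inversion. The forward step needs a single free ortho carbon; in 5 the other ortho carbon carries the formyl group.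

**5 to 2 and 4.** The aryl O–C(tertiary) bond is cut. A tertiary allylic ether cannot be made by direct displacement, so the bond is traced to a π‑allyl substitution at the more substituted terminus. The forward step needs kinetic control (branched ether) and a substrate with one free hydroxyl.

**2 to 1, and 4 to 3.** Two O–CH2 acetal bonds of 2 and the O–C(=O) bond of 4 are cut. Starting from 1 is a design improvement: the formyl group is present from the outset, it is the future C4, and its hydrogen bond to the ortho hydroxyl lets the other two hydroxyls be protected selectively. This avoids a statistical protection of a symmetrical triphenol and a separate formylation.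

**12 to 9 and 10, and 9 to 8.** The Cα=Cβ bond of the nitroalkene (the future C2–C3 bond) is cut by a nitroaldol condensation, and the acetal O–CH2 bond by protection. The forward condensation must leave the acetal intact, so it is run under buffered conditions.

## Other disconnections considered

**Alternative 1:** The cut lies inside ring A: C8–C8a, C6–C7 and C4a–C8a would be formed together from 3‑ethoxycyclobut‑2‑en‑1‑one A1 and the siloxy alkyne A2, which carries the prenyl chain on its alkyne carbon.
- Forward step: on heating, A1 should open to a vinylketene and add across A2; the resulting vinylcyclobutenone should reopen, close by 6π‑electrocyclisation and tautomerise to phenol A3 (a Danheiser‑type benzannulation).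
- In its favour: C8 is formed with the prenyl group already attached, so no sigmatropic shift is needed and a C6 isomer is structurally impossible. On prenyl regiocontrol this is the equal of the chosen plan. The three ring A oxygens emerge as three different functions (free hydroxyl on C8a, silyl ether on C7, ethyl ether on C5), which is better than in 7, where the distinction rests on one hydrogen bond.
- Against it: the benzannulation builds the one part of the molecule that can be bought. A1 and A2 are both multi‑step reagents. A3 still lacks C4 and all of ring C, so a formylation at C4a and an annulation like step 7 would follow anyway. The C5 ethyl ether would have to be cleaved at the end with a Lewis‑acidic halide, the conditions under which a prenyl group beside a free phenol is most prone to cyclise.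
- Comparison: the pericyclic cascade is neutral and at least as gentle toward the prenyl alkene as step 7, but the route would be several steps longer and would exchange easily removed acetals for an ethyl ether.

**Alternative 2:** Ring C is cut at C4–C4a and O1–C2, giving the prenylated phenol A4 and the epoxy aldehyde A5, a three‑carbon linchpin that brings C2, C3, C4 and ring B.
- Forward step: the bromomagnesium phenoxide of A4 should deliver the aldehyde carbon of A5 to the free ortho carbon through a six‑membered magnesium chelate. The phenol oxygen should then open the oxirane at its benzylic carbon with inversion (6‑endo, favoured over 5‑exo by the para‑alkoxyphenyl group), giving the 2,3‑trans diol A6 as both C4 epimers.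
- In its favour: the ring A partner needs no formyl group, and the C3 oxygen arrives as a real hydroxyl, so no nitro‑for‑oxygen exchange is needed. A5 could be made enantioenriched, which makes this the better plan for chiral flavan‑3,4‑diols or dihydroflavonols, although the achiral target cannot use that.
- Against it: A6 lies two oxidation levels below the flavonol, whereas 17 lies one below. Two oxidations would have to be run beside the prenyl alkene on a benzylic C4 alcohol that ionises very easily. A5 is a fragile electrophile toward a basic magnesium reagent. C‑attack para to the phenoxide oxygen is not excluded by structure, as it is with 7. A4 would come from a symmetrical triphenol by a statistical bis‑protection.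
- Comparison: the two plans are equal in convergency (two bonds, one ring, one operation) and about equal in steps before the key step; the alternative needs roughly one step more after it. The chosen plan is safer because polarity alone fixes both bonds and loss of water makes the annulation irreversible.

**Alternative 3:** Only C3–C4 is cut. O1–C2 would be made beforehand by O‑alkylation, so the substrate is dialdehyde A7, whose ring A formyl carbon is C4 and whose aliphatic formyl carbon is C3.
- Forward step: a thiazolium‑derived carbene with an amine base should add to the aromatic formyl group, and the resulting acyl anion equivalent should attack the aliphatic aldehyde (6‑exo‑trig intramolecular crossed benzoin reaction) to give acyloin A8 with the 2‑aryl and 3‑hydroxyl groups trans.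
- In its favour: A8 already has the C4 ketone and the C3 hydroxyl, so only one dehydrogenation and the deprotection would remain. That is two steps after the key step against four in the chosen plan, which is the better figure. No nitro compound or peroxide is needed, and the bond is made catalytically with full atom economy.
- Against it: A7 would have to be made from 7 by alkylating its hindered, hydrogen‑bonded phenol with a secondary benzylic α‑halo aldehyde equivalent and then unmasking the aldehyde, two to three extra steps in which acid unmasking collides with the MOM acetals. The resulting α‑aryl‑α‑aryloxy aldehyde is extremely enolisable. The carbene should prefer the unhindered aliphatic formyl group to the electron‑rich, doubly ortho‑substituted aromatic one, and its adduct with an α‑aryloxy aldehyde can expel the phenoxide and end as an acyl azolium instead of a benzoin.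
- Comparison: both plans use the same ring A aldehyde 7, so they are equal in prenyl regiocontrol. In the chosen plan the stabilised nitronate has only the neighbouring formyl group to attack, whereas here chemoselectivity between two aldehydes must come from the catalyst. Total step count would be about equal or one longer, with a more fragile intermediate.

Key step: step 7

## Steps

**Step 1**
Reactants: 1 2,4,6‑trihydroxybenzaldehyde
Product: 2 2‑hydroxy‑4,6‑bis(methoxymethoxy)benzaldehyde
Conditions: MOMCl (2.2 equiv), i‑Pr2NEt, CH2Cl2, 0 °C to rt
Reagents that add atoms: chloromethyl methyl ether, COCCl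
Why: Base‑mediated O‑alkylation (acetal formation) of the para hydroxyl and one of the two equivalent ortho hydroxyls; the remaining ortho hydroxyl is locked in a hydrogen bond to the formyl group and is much less nucleophilic, a well‑known selectivity of 2,4,6‑trihydroxyaryl carbonyl compounds.

**Step 2**
Reactants: 3 2‑methylbut‑3‑en‑2‑ol
Product: 4 methyl 2‑methylbut‑3‑en‑2‑yl carbonate
Conditions: n‑BuLi, THF, −78 °C; then ClCO2Me, −78 °C to rt
Reagents that add atoms: methyl chloroformate, COC(=O)Cl
Why: O‑Acylation of the lithium alkoxide of the tertiary alcohol; deprotonation first avoids the sluggish reaction of a tertiary alcohol with a chloroformate under amine conditions.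

**Step 3**
Reactants: 2 2‑hydroxy‑4,6‑bis(methoxymethoxy)benzaldehyde; 4 methyl 2‑methylbut‑3‑en‑2‑yl carbonate
Product: 5 2‑[(2‑methylbut‑3‑en‑2‑yl)oxy]‑4,6‑bis(methoxymethoxy)benzaldehyde
Conditions: Pd(PPh3)4 (5 mol %), THF, 0 °C to rt
Reagents that add atoms: none
Why: Tsuji–Trost O‑allylation: zerovalent palladium ionises 4 with loss of CO2, the methoxide set free deprotonates the phenol, and the phenoxide attacks the 1,1‑dimethylallyl complex of divalent palladium at its more substituted terminus, the usual kinetic outcome for oxygen nucleophiles; low temperature and short reaction time should keep the branched ether from re‑ionising.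

**Step 4**
Reactants: 5 2‑[(2‑methylbut‑3‑en‑2‑yl)oxy]‑4,6‑bis(methoxymethoxy)benzaldehyde
Product: 7 2‑hydroxy‑4,6‑bis(methoxymethoxy)‑3‑prenylbenzaldehyde, via ortho‑dienone 6 (not isolated)
Conditions: PhNEt2, 120 °C
Reagents that add atoms: none
Why: Aromatic Claisen rearrangement; the [3,3] shift can reach only the one unsubstituted ortho carbon, allyl inversion converts the 1,1‑dimethylallyl ether into a prenyl group, and tautomerisation of dienone 6 restores the hydrogen‑bonded phenol. The basic solvent suppresses acid‑induced loss of the tertiary allyl group.

**Step 5**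
Reactants: 8 4‑hydroxybenzaldehyde
Product: 9 4‑(methoxymethoxy)benzaldehyde
Conditions: MOMCl, i‑Pr2NEt, CH2Cl2, 0 °C to rt
Reagents that add atoms: chloromethyl methyl ether, COCCl
Why: Standard phenol protection; the same acetal as on ring A allows one final deprotection and keeps the later nitroalkene from becoming a phenoxide‑deactivated, polymerisable acceptor.

**Step 6**
Reactants: 9 4‑(methoxymethoxy)benzaldehyde; 10 nitromethane
Product: 12 (E)‑1‑(methoxymethoxy)‑4‑(2‑nitroethenyl)benzene, via nitroaldol 11 (not isolated)
Conditions: NH4OAc (0.5 equiv), 10 as solvent, 90 °C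
Reagents that add atoms: none
Why: Henry condensation: nitroaldol addition followed by loss of water gives the conjugated, thermodynamically favoured E nitroalkene; the ammonium acetate buffer is mild enough for the aryl MOM ether.

**Step 7**
Reactants: 7 2‑hydroxy‑4,6‑bis(methoxymethoxy)‑3‑prenylbenzaldehyde; 12 (E)‑1‑(methoxymethoxy)‑4‑(2‑nitroethenyl)benzene
Product: 15 5,7‑bis(methoxymethoxy)‑2‑[4‑(methoxymethoxy)phenyl]‑3‑nitro‑8‑prenyl‑2H‑chromene (racemic), via oxa‑Michael adduct 13 (not isolated), via 3‑nitrochroman‑4‑ol 14 (not isolated)
Conditions: DABCO (1,4‑diazabicyclo[2.2.2]octane, 0.5 equiv), MeCN, 4 Å MS, 50 °C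
Reagents that add atoms: none
Why: The amine deprotonates the single free phenol of 7 and the phenoxide adds to the benzylic β‑carbon of 12 (oxa‑Michael addition, O1–C2), giving the nitronate of 13. The nitronate carbon then attacks the neighbouring formyl carbon in an intramolecular Henry reaction (C3–C4), closing ring C in the 6‑exo‑trig mode to give 14. E1cB loss of water from 14 (acidic C3–H, benzylic C4–OH activated by the ring A donors) gives the conjugated nitrochromene and pulls the reversible sequence forward. The closest known reaction type is the amine‑catalysed condensation of salicylaldehydes with β‑nitrostyrenes to 2‑aryl‑3‑nitro‑2H‑chromenes. The C2 stereocentre forms without control under the achiral catalyst (racemate), which is acceptable because C2 becomes sp2 in step 10. The step needs regioselectivity in both bond formations: polarity fixes oxygen‑to‑β‑carbon and nitronate‑carbon‑to‑carbonyl bonding. Because 7 has one free hydroxyl, flanked by the prenyl‑bearing and formyl‑bearing carbons, ring C can close only to the 8‑prenyl isomer. The conditions are neither acidic nor oxidising, so the prenyl alkene and the acetals are spared.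

**Step 8**
Reactants: 15 5,7‑bis(methoxymethoxy)‑2‑[4‑(methoxymethoxy)phenyl]‑3‑nitro‑8‑prenyl‑2H‑chromene
Product: 16 3,4‑epoxy‑5,7‑bis(methoxymethoxy)‑2‑[4‑(methoxymethoxy)phenyl]‑3‑nitro‑8‑prenylchromane (racemic, oxirane anti to the 2‑aryl group)
Conditions: 30% aq H2O2 (excess), NaOH (0.3 equiv), THF–MeOH, 0 °C
Reagents that add atoms: hydrogen peroxide, OO
Why: Weitz–Scheffer‑type nucleophilic epoxidation: hydroperoxide adds to C4 of the nitroalkene, preferentially anti to the 2‑aryl group, and the nitronate closes on oxygen with loss of hydroxide. The electron‑rich prenyl alkene is inert to a nucleophilic oxidant, and the α‑effect nucleophile compensates for the donor‑substituted, less electrophilic C4. The relative configuration is of no consequence.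

**Step 9**
Reactants: 16 3,4‑epoxy‑5,7‑bis(methoxymethoxy)‑2‑[4‑(methoxymethoxy)phenyl]‑3‑nitro‑8‑prenylchromane
Product: 17 4‑hydroxy‑5,7‑bis(methoxymethoxy)‑2‑[4‑(methoxymethoxy)phenyl]‑8‑prenylchroman‑3‑one (racemic, diastereomer mixture)
Conditions: THF–H2O (3:1), NaHCO3, 40 °C
Reagents that add atoms: water, O
Why: Hydrolytic opening of an α‑nitro epoxide: water attacks C4, the only oxirane carbon open to substitution and a benzylic centre stabilised by the C5 and C7 alkoxy groups and O1, and the C3 alkoxide expels nitrite to give the ketone. Bicarbonate holds the liberated nitrous acid as nitrite and prevents acid‑induced dehydration of the ketol.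

**Step 10**
Reactants: 17 4‑hydroxy‑5,7‑bis(methoxymethoxy)‑2‑[4‑(methoxymethoxy)phenyl]‑8‑prenylchroman‑3‑one
Product: 19 3‑hydroxy‑5,7‑bis(methoxymethoxy)‑2‑[4‑(methoxymethoxy)phenyl]‑8‑prenyl‑4H‑chromen‑4‑one, via chroman‑3,4‑dione 18 (not isolated)
Conditions: Dess–Martin periodinane (1.2 equiv), pyridine, CH2Cl2, 0 °C to rt
Reagents that add atoms: none
Why: Dess–Martin oxidation of the benzylic secondary alcohol gives dione 18, whose C2–H (α to the C3 ketone, benzylic, α to O1) enolises at once to the aromatic 3‑hydroxy‑4‑pyranone 19. Any 3‑hydroxy‑4‑keto isomer formed from 17 by enediol equilibration would give the same dione, and the reagent leaves the alkene and acetals untouched.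

**Step 11**
Reactants: 19 3‑hydroxy‑5,7‑bis(methoxymethoxy)‑2‑[4‑(methoxymethoxy)phenyl]‑8‑prenyl‑4H‑chromen‑4‑one
Product: 20 8‑prenylkaempferol
Conditions: 3 M aq HCl, MeOH, 50 °C
Reagents that add atoms: none
Why: Acid‑catalysed transacetalisation removes the three MOM groups as dimethoxymethane; moderate acid strength and temperature are chosen so that the prenyl alkene is not protonated and does not cyclise onto the 7‑hydroxyl.

## Compound list

1 | 2,4,6‑trihydroxybenzaldehyde | O=Cc1c(O)cc(O)cc1O | starting material
2 | 2‑hydroxy‑4,6‑bis(methoxymethoxy)benzaldehyde | COCOc1cc(O)c(C=O)c(OCOC)c1 | intermediate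
3 | 2‑methylbut‑3‑en‑2‑ol | C=CC(C)(C)O | starting material
4 | methyl 2‑methylbut‑3‑en‑2‑yl carbonate | C=CC(C)(C)OC(=O)OC | intermediate
5 | 2‑[(2‑methylbut‑3‑en‑2‑yl)oxy]‑4,6‑bis(methoxymethoxy)benzaldehyde | C=CC(C)(C)Oc1cc(OCOC)cc(OCOC)c1C=O | intermediate
6 | 2,4‑bis(methoxymethoxy)‑5‑(3‑methylbut‑2‑en‑1‑yl)‑6‑oxocyclohexa‑1,3‑diene‑1‑carbaldehyde (racemic, not isolated) | CC(C)=CCC1C(=O)C(C=O)=C(OCOC)C=C1OCOC | intermediate
7 | 2‑hydroxy‑4,6‑bis(methoxymethoxy)‑3‑(3‑methylbut‑2‑en‑1‑yl)benzaldehyde | CC(C)=CCc1c(O)c(C=O)c(OCOC)cc1OCOC | intermediate
8 | 4‑hydroxybenzaldehyde | O=Cc1ccc(O)cc1 | starting material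
9 | 4‑(methoxymethoxy)benzaldehyde | COCOc1ccc(C=O)cc1 | intermediate
10 | nitromethane | C[N+](=O)[O-] | starting material
11 | 1‑[4‑(methoxymethoxy)phenyl]‑2‑nitroethan‑1‑ol (racemic, not isolated) | COCOc1ccc(C(O)C[N+](=O)[O-])cc1 | intermediate
12 | (E)‑1‑(methoxymethoxy)‑4‑(2‑nitroethenyl)benzene | COCOc1ccc(/C=C/[N+](=O)[O-])cc1 | intermediate
13 | 2‑{1‑[4‑(methoxymethoxy)phenyl]‑2‑nitroethoxy}‑4,6‑bis(methoxymethoxy)‑3‑(3‑methylbut‑2‑en‑1‑yl)benzaldehyde (racemic, not isolated) | CC(C)=CCc1c(OC(C[N+](=O)[O-])c2ccc(OCOC)cc2)c(C=O)c(OCOC)cc1OCOC | intermediate
14 | 5,7‑bis(methoxymethoxy)‑2‑[4‑(methoxymethoxy)phenyl]‑8‑(3‑methylbut‑2‑en‑1‑yl)‑3‑nitrochroman‑4‑ol (racemic, diastereomer mixture, not isolated) | CC(C)=CCc1c(OCOC)cc(OCOC)c2C(O)C([N+](=O)[O-])C(c3ccc(OCOC)cc3)Oc12 | intermediate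
15 | 5,7‑bis(methoxymethoxy)‑2‑[4‑(methoxymethoxy)phenyl]‑8‑(3‑methylbut‑2‑en‑1‑yl)‑3‑nitro‑2H‑chromene (racemic, one enantiomer drawn) | CC(C)=CCc1c(OCOC)cc(OCOC)c2C=C([N+](=O)[O-])[C@H](c3ccc(OCOC)cc3)Oc12 | intermediate
16 | 3,4‑epoxy‑5,7‑bis(methoxymethoxy)‑2‑[4‑(methoxymethoxy)phenyl]‑8‑(3‑methylbut‑2‑en‑1‑yl)‑3‑nitrochromane (racemic, oxirane anti to the 2‑aryl group, one enantiomer drawn) | CC(C)=CCc1c(OCOC)cc(OCOC)c2c1O[C@@H](c3ccc(OCOC)cc3)[C@]4([N+](=O)[O-])O[C@H]24 | intermediate
17 | 4‑hydroxy‑5,7‑bis(methoxymethoxy)‑2‑[4‑(methoxymethoxy)phenyl]‑8‑(3‑methylbut‑2‑en‑1‑yl)chroman‑3‑one (racemic, configuration at C2 and C4 not defined) | CC(C)=CCc1c(OCOC)cc(OCOC)c2c1OC(c3ccc(OCOC)cc3)C(=O)C2O | intermediate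
18 | 5,7‑bis(methoxymethoxy)‑2‑[4‑(methoxymethoxy)phenyl]‑8‑(3‑methylbut‑2‑en‑1‑yl)chromane‑3,4‑dione (racemic, not isolated) | CC(C)=CCc1c(OCOC)cc(OCOC)c2c1OC(c3ccc(OCOC)cc3)C(=O)C2=O | intermediate
19 | 3‑hydroxy‑5,7‑bis(methoxymethoxy)‑2‑[4‑(methoxymethoxy)phenyl]‑8‑(3‑methylbut‑2‑en‑1‑yl)‑4H‑chromen‑4‑one | CC(C)=CCc1c(OCOC)cc(OCOC)c2c(=O)c(O)c(-c3ccc(OCOC)cc3)oc12 | intermediate
20 | 8‑prenylkaempferol, 3,5,7‑trihydroxy‑2‑(4‑hydroxyphenyl)‑8‑(3‑methylbut‑2‑en‑1‑yl)‑4H‑chromen‑4‑one (no stereocentre) | CC(C)=CCc1c(O)cc(O)c2c(=O)c(O)c(-c3ccc(O)cc3)oc12 | target

## Step count and least certain steps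

Total step count: 11. Longest linear sequence: 8 steps (steps 1, 3, 4, 7, 8, 9, 10, 11, from compound 1).

**Step 7 (key step).** The most likely failure is stalling at the reversible oxa‑Michael stage. The formyl group of 7 is deactivated by three donor oxygens and shielded by two ortho substituents, so the Henry closure may be slow while the amine oligomerises 12. The fallback sets out from 7 and returns at 15. Condensation of 7 with butan‑1‑amine (MgSO4, CH2Cl2) should give 2‑[(E)‑(butylimino)methyl]‑3,5‑bis(methoxymethoxy)‑6‑prenylphenol F1. Heated with 12 and catalytic benzoic acid in toluene, the protonated imine is a much better electrophile than the aldehyde: oxa‑Michael addition and nitro‑Mannich closure should give the 4‑(butylamino)‑3‑nitrochroman F2, which loses butan‑1‑amine by β‑elimination to give 15.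

**Step 3.** The most likely failure is loss of branched selectivity. The hydrogen‑bonded phenoxide of 2 is a weak nucleophile and a good leaving group, so the tertiary ether can re‑ionise on palladium and drift to the linear prenyl ether, which would give the 1,1‑dimethylallyl isomer in step 4. The fallback sets out from 2 and returns at 7, so that 4 and steps 3 and 4 are not needed. Allyl bromide with K2CO3 in DMF should give 2‑(allyloxy)‑4,6‑bis(methoxymethoxy)benzaldehyde F3. Thermal Claisen rearrangement (PhNEt2, 190 °C) should move the allyl group to the only free ortho carbon, giving 3‑allyl‑2‑hydroxy‑4,6‑bis(methoxymethoxy)benzaldehyde F4. Cross‑metathesis of F4 with 2‑methylbut‑2‑ene (second‑generation Grubbs catalyst, CH2Cl2, 40 °C) should then convert the allyl group into the prenyl group of 7.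

**Step 9.** The most likely failure is ionisation at C4 that outruns capture by water: the donor‑stabilised cation or the ketol can lose water through the C2 enol toward a 3‑hydroxyflavylium species, and any free nitrous acid can nitrosate the electron‑rich rings. The fallback sets out from 16 and returns at 17. Cesium acetate in DMF (CsOAc, rt) should open the oxirane bimolecularly at C4, as other anionic nucleophiles do with α‑nitro epoxides, to give the 4‑acetoxychroman‑3‑one F5 with loss of nitrite. Brief methanolysis (K2CO3, MeOH, 0 °C, argon) should release 17.

**Step 10.** The most likely failure is over‑oxidation: the enolic 3‑hydroxychromone formed in the flask can bind the hypervalent iodine reagent and take up a ligand at C2. The fallback sets out from 16 and returns at 19, avoiding both the ketol and the iodine reagent. Lithium bromide (LiBr, THF, 0 °C) should open the nitro epoxide to the 4‑bromochroman‑3‑one F6 (halide opening of α‑nitro epoxides to α‑halo ketones). Kornblum oxidation of F6 (DMSO, NaHCO3, rt) should give dione 18, which tautomerises to 19.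

## Further compounds

F1 | step 7 | 2‑[(E)‑(butylimino)methyl]‑3,5‑bis(methoxymethoxy)‑6‑(3‑methylbut‑2‑en‑1‑yl)phenol | CCCC/N=C/c1c(O)c(CC=C(C)C)c(OCOC)cc1OCOC
F2 | step 7 | N‑butyl‑5,7‑bis(methoxymethoxy)‑2‑[4‑(methoxymethoxy)phenyl]‑8‑(3‑methylbut‑2‑en‑1‑yl)‑3‑nitrochroman‑4‑amine (racemic, diastereomer mixture) | CCCCNC1c2c(OCOC)cc(OCOC)c(CC=C(C)C)c2OC(c3ccc(OCOC)cc3)C1[N+](=O)[O-]
F3 | step 3 | 2‑(allyloxy)‑4,6‑bis(methoxymethoxy)benzaldehyde | C=CCOc1cc(OCOC)cc(OCOC)c1C=O
F4 | step 3 | 3‑allyl‑2‑hydroxy‑4,6‑bis(methoxymethoxy)benzaldehyde | C=CCc1c(O)c(C=O)c(OCOC)cc1OCOC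
F5 | step 9 | 5,7‑bis(methoxymethoxy)‑2‑[4‑(methoxymethoxy)phenyl]‑8‑(3‑methylbut‑2‑en‑1‑yl)‑3‑oxochroman‑4‑yl acetate (racemic, diastereomer mixture) | CC(=O)OC1C(=O)C(c2ccc(OCOC)cc2)Oc3c(CC=C(C)C)c(OCOC)cc(OCOC)c13
F6 | step 10 | 4‑bromo‑5,7‑bis(methoxymethoxy)‑2‑[4‑(methoxymethoxy)phenyl]‑8‑(3‑methylbut‑2‑en‑1‑yl)chroman‑3‑one (racemic, diastereomer mixture) | BrC1C(=O)C(c2ccc(OCOC)cc2)Oc3c(CC=C(C)C)c(OCOC)cc(OCOC)c13
A1 | alternative 1 | 3‑ethoxycyclobut‑2‑en‑1‑one | CCOC1=CC(=O)C1
A2 | alternative 1 | triisopropyl[(5‑methylhex‑4‑en‑1‑yn‑1‑yl)oxy]silane | CC(C)=CCC#CO[Si](C(C)C)(C(C)C)C(C)C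
A3 | alternative 1 | 5‑ethoxy‑2‑(3‑methylbut‑2‑en‑1‑yl)‑3‑[(triisopropylsilyl)oxy]phenol | CCOc1cc(O)c(CC=C(C)C)c(O[Si](C(C)C)(C(C)C)C(C)C)c1
A4 | alternative 2 | 3,5‑bis(methoxymethoxy)‑2‑(3‑methylbut‑2‑en‑1‑yl)phenol | CC(C)=CCc1c(O)cc(OCOC)cc1OCOC
A5 | alternative 2 | trans‑3‑[4‑(methoxymethoxy)phenyl]oxirane‑2‑carbaldehyde (racemic, one enantiomer drawn) | COCOc1ccc([C@H]2O[C@@H]2C=O)cc1
A6 | alternative 2 | 2,3‑trans‑5,7‑bis(methoxymethoxy)‑2‑[4‑(methoxymethoxy)phenyl]‑8‑(3‑methylbut‑2‑en‑1‑yl)chroman‑3,4‑diol (racemic, one enantiomer drawn, both C4 epimers) | CC(C)=CCc1c(OCOC)cc(OCOC)c2c1O[C@H](c1ccc(OCOC)cc1)[C@@H](O)C2O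
A7 | alternative 3 | 2‑[2‑formyl‑3,5‑bis(methoxymethoxy)‑6‑(3‑methylbut‑2‑en‑1‑yl)phenoxy]‑2‑[4‑(methoxymethoxy)phenyl]acetaldehyde (racemic) | CC(C)=CCc1c(OC(C=O)c2ccc(OCOC)cc2)c(C=O)c(OCOC)cc1OCOC
A8 | alternative 3 | trans‑3‑hydroxy‑5,7‑bis(methoxymethoxy)‑2‑[4‑(methoxymethoxy)phenyl]‑8‑(3‑methylbut‑2‑en‑1‑yl)chroman‑4‑one (racemic, one enantiomer drawn) | O=C1c2c(OCOC)cc(OCOC)c(CC=C(C)C)c2O[C@H](c2ccc(OCOC)cc2)[C@H]1O
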